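**Retrosynthetic overview**
1. Target 22 ⇐ 2β,3β-vinyl epoxide 21: the last bond formed is C2–O, by anti hydrolysis, with both acetates already in place.
2. 11-membered ring ⇐ C1–C14 B-alkyl Suzuki macrocyclisation, after a C8–C9 Nozaki–Hiyama–Kishi union of bis(enol triflate) 11 with aldehyde 17 (C12 set by Cu-catalysed allylic alkylation).
3. Cyclopentane ⇐ C7–C16 Rauhut–Currier closure onto the only free enone arm of epoxy-enone 8, then convex-face hydrogenation to set C7.
4. Key C–O step: catalyst-controlled epoxidation of racemic dienone 5 → 6 makes C2–O and C3–O and selects C4; the oxirane then blocks one enone arm and one enolisation site until it is opened to the trans-diol.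
5. Ring order: cyclohexenone (Robinson) → oxirane → cyclopentane → 11-membered ring → oxirane opened.

Assumption: intermediates carry the trinervitane locants of the target (six-ring C1–C2–C3–C4–C16–C15, five-ring C4–C5–C6–C7–C16, C17 = CH3 on C15, C18 = CH3 on C4, chain C8(=C19)–C9…C14, C20 on C12); β is the face of C18.

Step 1
Reactants: 1 2-methylpent-4-enal (racemic); 2 pent-1-en-3-one
Product: 4 rac-2,4-dimethyl-4-(prop-2-en-1-yl)cyclohex-2-en-1-one, via Michael adduct 3 (not isolated)
Conditions: pyrrolidine (cat.), AcOH (cat.), PhMe, 70 °C; then KOH, MeOH, 60 °C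
Reagents that add atoms: none
Why: Robinson annulation (enamine Michael addition of the α-branched aldehyde to ethyl vinyl ketone, then intramolecular aldol condensation) builds the cyclohexenone with the C4 quaternary centre (racemic) and the C15 methyl in place.

Step 2
Reactants: 4 rac-2,4-dimethyl-4-(prop-2-en-1-yl)cyclohex-2-en-1-one
Product: 5 rac-2,4-dimethyl-4-(prop-2-en-1-yl)cyclohexa-2,5-dien-1-one
Conditions: IBX (2.5 equiv), DMSO/PhF, 60 °C
Reagents that add atoms: none
Why: IBX α,β-dehydrogenation of the ketone can only introduce the C2=C3 double bond (C15 is already sp2, C4 is quaternary), giving the cross-conjugated dienone below the temperature at which 4-allyl dienones rearrange.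

Step 3
Reactants: 5 rac-2,4-dimethyl-4-(prop-2-en-1-yl)cyclohexa-2,5-dien-1-one
Product: 6 (1R,5S,6R)-3,5-dimethyl-5-(prop-2-en-1-yl)-7-oxabicyclo[4.1.0]hept-3-en-2-one
Conditions: 9-amino-9-deoxy-epi-cinchona amine·2 TFA (10 mol%, antipode chosen for the 1R,6R oxirane), 50% aq. H2O2 (1.2 equiv), dioxane, 30 °C; silica separation from the C5-epimeric epoxide
Reagents that add atoms: hydrogen peroxide, OO
Why: Proposed new method: the chiral primary amine forms an iminium ion with the dienone, the quinuclidinium-bound hydroperoxide adds to the unsubstituted β-carbon (the 2-methyl arm is deactivated) on the catalyst-defined π-face and the peroxy-enamine closes to the oxirane, so each enantiomer of 5 is epoxidised on the same local face and (R)-5 gives 6 (oxirane cis to the C4 methyl, maximum 50%) while (S)-5 gives a separable C5 epimer, which fixes C2, C3 and, by selection, C4; the closest known reaction type is the primary-amine (iminium) catalysed asymmetric Weitz–Scheffer epoxidation of simple cyclic enones, not yet shown as a stereodivergent resolution of racemic cross-conjugated dienones.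

Step 4
Reactants: 6 (1R,5S,6R)-3,5-dimethyl-5-(prop-2-en-1-yl)-7-oxabicyclo[4.1.0]hept-3-en-2-one; 7 but-3-en-2-one
Product: 8 (1R,5S,6R)-3,5-dimethyl-5-[(2E)-4-oxopent-2-en-1-yl]-7-oxabicyclo[4.1.0]hept-3-en-2-one
Conditions: Hoveyda–Grubbs II (5 mol%), 7 (4 equiv), CH2Cl2, 40 °C
Reagents that add atoms: none
Why: Olefin cross-metathesis of the allyl group with excess methyl vinyl ketone gives the (E)-enone, while the trisubstituted ring enone is metathesis-inert.

Step 5
Reactants: 8 (1R,5S,6R)-3,5-dimethyl-5-[(2E)-4-oxopent-2-en-1-yl]-7-oxabicyclo[4.1.0]hept-3-en-2-one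
Product: 9 7-acetyl-2β,3β-epoxy-4β,15-dimethyl-16βH-cis-hydrind-6-en-1-one (C15 epimers)
Conditions: PBu3 (20 mol%), t-BuOH, 40 °C
Reagents that add atoms: none
Why: Intramolecular Rauhut–Currier reaction: the phosphine adds to the unhindered side-chain enone and the resulting C7 enolate adds to C16 of the ring enone (the other arm is blocked as the oxirane) from the α face that carries the tether, giving the cis ring fusion (H16 β) and regenerating the C6=C7 enone.

Step 6
Reactants: 9 7-acetyl-2β,3β-epoxy-4β,15-dimethyl-16βH-cis-hydrind-6-en-1-one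
Product: 10 7α-acetyl-2β,3β-epoxy-4β,15-dimethyl-7βH,16βH-cis-hydrindan-1-one (C15 epimers)
Conditions: H2 (1 atm), Pd/C, EtOAc, 0 °C → rt
Reagents that add atoms: none
Why: Heterogeneous hydrogenation of the enone from the convex β face of the cis-hydrindane puts H7 β and the acetyl group on the concave α face, cis to C15.

Step 7
Reactants: 10 7α-acetyl-2β,3β-epoxy-4β,15-dimethyl-7βH,16βH-cis-hydrindan-1-one
Product: 11 2β,3β-epoxy-4β,15-dimethyl-7α-[1-(triflyloxy)ethenyl]-cis-hydrind-1(15)-en-1-yl triflate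
Conditions: KHMDS (2.4 equiv), THF, −78 °C; PhNTf2 (2.5 equiv), −78 → 0 °C
Reagents that add atoms: N-phenyl-bis(trifluoromethanesulfonimide), O=S(=O)(N(c1ccccc1)S(=O)(=O)C(F)(F)F)C(F)(F)F
Why: Double enol triflation traps the kinetic methyl enolate of the acetyl group (which also shields C7 from epimerisation) and the only possible C1 enolate (towards C15, because C2 is an oxirane carbon), fixing the C1=C15 tetrasubstituted alkene.

Step 8
Reactants: 12 2-(2-bromoethyl)-1,3-dioxolane; 13 (E)-1,4-dibromobut-2-ene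
Product: 15 2-[(3S)-3-(bromomethyl)pent-4-en-1-yl]-1,3-dioxolane, via Grignard reagent 14 (not isolated)
Conditions: Mg, THF, 25 °C; then 13, CuTC (3 mol%), chiral phosphoramidite (antipode chosen for S), CH2Cl2, −78 °C
Reagents that add atoms: none
Why: Copper-catalysed asymmetric allylic alkylation (SN2′) of the symmetrical dibromide with the Grignard reagent gives the branched homoallylic bromide, and the chiral ligand sets C12 (S).

Step 9
Reactants: 15 2-[(3S)-3-(bromomethyl)pent-4-en-1-yl]-1,3-dioxolane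
Product: 16 (2S)-4-(1,3-dioxolan-2-yl)-2-ethenylbutyl acetate
Conditions: KOAc, 18-crown-6 (cat.), DMF, 50 °C
Reagents that add atoms: potassium acetate, CC(=O)[O-].[K+]
Why: SN2 displacement of the primary bromide by acetate installs the C20 acetate without touching the stereocentre.

Step 10
Reactants: 16 (2S)-4-(1,3-dioxolan-2-yl)-2-ethenylbutyl acetate
Product: 17 (2S)-2-ethenyl-5-oxopentyl acetate
Conditions: 1 M HCl, THF, 25 °C
Reagents that add atoms: water, O
Why: Acid-catalysed acetal hydrolysis unmasks the C9 aldehyde and leaves the acetate intact.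

Step 11
Reactants: 11 2β,3β-epoxy-4β,15-dimethyl-7α-[1-(triflyloxy)ethenyl]-cis-hydrind-1(15)-en-1-yl triflate; 17 (2S)-2-ethenyl-5-oxopentyl acetate
Product: 18 (9S,12S)-20-acetoxy-2β,3β-epoxy-1-(triflyloxy)-1,14-secotrinervita-1(15),8(19),13-trien-9-ol
Conditions: CrCl2 (4 equiv), NiCl2 (2 mol%), Kishi chiral sulfonamide ligand, Et3N, THF, 25 °C
Reagents that add atoms: none
Why: Nozaki–Hiyama–Kishi coupling: Ni(0) inserts only into the unhindered 1,1-disubstituted alkenyl triflate (the tetrasubstituted C1 triflate is inert), and the alkenylchromium adds to the aldehyde under control of the chiral ligand to give the (9S)-allylic alcohol with the C8(19) exo-methylene.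

Step 12
Reactants: 18 (9S,12S)-20-acetoxy-2β,3β-epoxy-1-(triflyloxy)-1,14-secotrinervita-1(15),8(19),13-trien-9-ol
Product: 20 (9S,12R)-20-acetoxy-2β,3β-epoxytrinervita-1(15),8(19)-dien-9-ol, via C14 alkylborane 19 (not isolated)
Conditions: 9-BBN (2.2 equiv), THF, 0 → 25 °C; then slow addition to Pd(dppf)Cl2 (20 mol%), AsPh3, Cs2CO3, DMF/THF/H2O, 1 mM, 40 °C
Reagents that add atoms: none
Why: Chemoselective hydroboration of the monosubstituted vinyl group (the 1,1-disubstituted C8=C19 is flanked by two branched carbons) followed by intramolecular B-alkyl Suzuki–Miyaura coupling with the C1 enol triflate at high dilution closes the 11-membered ring across the α face.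

Step 13
Reactants: 20 (9S,12R)-20-acetoxy-2β,3β-epoxytrinervita-1(15),8(19)-dien-9-ol
Product: 21 (9S,12R)-2β,3β-epoxytrinervita-1(15),8(19)-diene-9,20-diyl diacetate
Conditions: Ac2O, pyridine, DMAP (cat.), CH2Cl2, 0 °C → rt
Reagents that add atoms: acetic anhydride, CC(=O)OC(C)=O
Why: DMAP-catalysed acylation of the only free hydroxyl (C9) gives the diacetate while the diol is still masked as the oxirane.

Step 14
Reactants: 21 (9S,12R)-2β,3β-epoxytrinervita-1(15),8(19)-diene-9,20-diyl diacetate
Product: 22 CNP0193272.1, (2R,3R,4S,7R,9S,12R,16S)-2,3-dihydroxytrinervita-1(15),8(19)-diene-9,20-diyl diacetate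
Conditions: HClO4 (cat.), THF/H2O, 0 °C
Reagents that add atoms: water, O
Why: Acid-catalysed anti (SN2-like) hydrolysis of the vinyl epoxide at the allylic carbon C2 from the α face inverts C2 and retains C3, giving the 2α,3β-trans-diol (2R,3R).

**Compound list**
1 | 2-methylpent-4-enal (racemic) | C=CCC(C)C=O | starting material
2 | pent-1-en-3-one (ethyl vinyl ketone) | C=CC(=O)CC | starting material
3 | rac-2-methyl-5-oxo-2-(prop-2-en-1-yl)heptanal | O=CC(C)(CC=C)CCC(=O)CC | intermediate (not isolated)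
4 | rac-2,4-dimethyl-4-(prop-2-en-1-yl)cyclohex-2-en-1-one | C=CCC1(C)CCC(=O)C(C)=C1 | intermediate
5 | rac-2,4-dimethyl-4-(prop-2-en-1-yl)cyclohexa-2,5-dien-1-one | C=CCC1(C)C=CC(=O)C(C)=C1 | intermediate
6 | (1R,5S,6R)-3,5-dimethyl-5-(prop-2-en-1-yl)-7-oxabicyclo[4.1.0]hept-3-en-2-one (oxirane cis to the ring methyl) | C=CC[C@@]1(C)C=C(C)C(=O)[C@@H]2O[C@H]12 | intermediate
7 | but-3-en-2-one (methyl vinyl ketone) | C=CC(C)=O | starting material
8 | (1R,5S,6R)-3,5-dimethyl-5-[(2E)-4-oxopent-2-en-1-yl]-7-oxabicyclo[4.1.0]hept-3-en-2-one | CC(=O)/C=C/C[C@@]1(C)C=C(C)C(=O)[C@@H]2O[C@H]12 | intermediate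
9 | 7-acetyl-2β,3β-epoxy-4β,15-dimethyl-16βH-cis-hydrind-6-en-1-one (C1 ketone, C6=C7, C15 epimers) | CC(=O)C1=CC[C@]2(C)[C@H]3O[C@H]3C(=O)C(C)[C@H]12 | intermediate
10 | 7α-acetyl-2β,3β-epoxy-4β,15-dimethyl-7βH,16βH-cis-hydrindan-1-one (C15 epimers) | CC(=O)[C@@H]1CC[C@]2(C)[C@H]3O[C@H]3C(=O)C(C)[C@H]12 | intermediate
11 | 2β,3β-epoxy-4β,15-dimethyl-7α-[1-(triflyloxy)ethenyl]-cis-hydrind-1(15)-en-1-yl triflate | C=C(OS(=O)(=O)C(F)(F)F)[C@@H]1CC[C@]2(C)[C@H]3O[C@H]3C(OS(=O)(=O)C(F)(F)F)=C(C)[C@H]12 | intermediate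
12 | 2-(2-bromoethyl)-1,3-dioxolane | BrCCC1OCCO1 | starting material
13 | (E)-1,4-dibromobut-2-ene | BrC/C=C/CBr | starting material
14 | [2-(1,3-dioxolan-2-yl)ethyl]magnesium bromide | Br[Mg]CCC1OCCO1 | intermediate (not isolated)
15 | 2-[(3S)-3-(bromomethyl)pent-4-en-1-yl]-1,3-dioxolane | C=C[C@@H](CBr)CCC1OCCO1 | intermediate
16 | (2S)-4-(1,3-dioxolan-2-yl)-2-ethenylbutyl acetate | C=C[C@@H](COC(C)=O)CCC1OCCO1 | intermediate
17 | (2S)-2-ethenyl-5-oxopentyl acetate | O=CCC[C@H](COC(C)=O)C=C | intermediate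
18 | (9S,12S)-20-acetoxy-2β,3β-epoxy-1-(triflyloxy)-1,14-secotrinervita-1(15),8(19),13-trien-9-ol | C=C([C@@H](O)CC[C@H](COC(C)=O)C=C)[C@@H]1CC[C@]2(C)[C@H]3O[C@H]3C(OS(=O)(=O)C(F)(F)F)=C(C)[C@H]12 | intermediate
19 | C14 B-alkyl-9-BBN adduct of 18, with C9–OH bound as its 9-BBN borinate | C=C([C@@H](OB1C2CCCC1CCC2)CC[C@H](COC(C)=O)CCB1C2CCCC1CCC2)[C@@H]1CC[C@]2(C)[C@H]3O[C@H]3C(OS(=O)(=O)C(F)(F)F)=C(C)[C@H]12 | intermediate (not isolated)
20 | (9S,12R)-20-acetoxy-2β,3β-epoxytrinervita-1(15),8(19)-dien-9-ol | C=C1[C@@H](O)CC[C@H](COC(C)=O)CCC2=C(C)[C@@H]3[C@H]1CC[C@]3(C)[C@H]4O[C@@H]24 | intermediate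
21 | (9S,12R)-2β,3β-epoxytrinervita-1(15),8(19)-diene-9,20-diyl diacetate | C=C1[C@@H](OC(C)=O)CC[C@H](COC(C)=O)CCC2=C(C)[C@@H]3[C@H]1CC[C@]3(C)[C@H]4O[C@@H]24 | intermediate
22 | CNP0193272.1, (2R,3R,4S,7R,9S,12R,16S)-2,3-dihydroxytrinervita-1(15),8(19)-diene-9,20-diyl diacetate | C=C1[C@@H](OC(C)=O)CC[C@H](COC(C)=O)CCC2=C(C)[C@@H]3[C@H]1CC[C@]3(C)[C@@H](O)[C@@H]2O | target

**Totals and risks**
Total step count: 14. Longest linear sequence: 11 (steps 1–7 and 11–14).

Steps most likely to fail:

Step 3 (the proposed new epoxidation). Catalyst control over the π-face and over the choice of enone arm may be incomplete, and the yield is capped at 50%. The fallback sets out from 5 and returns at 6. Ordinary Weitz–Scheffer epoxidation (t-BuOOH, DBU, CH2Cl2, 0 °C) of the less substituted enone gives, after silica removal of the C5 epimer, the racemic epoxide rac-(1R*,5S*,6R*)-3,5-dimethyl-5-(prop-2-en-1-yl)-7-oxabicyclo[4.1.0]hept-3-en-2-one F1. Preparative chiral SFC then delivers 6.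

Step 5 (Rauhut–Currier closure). The acceptor is α-methylated and neopentylic, and the phosphine could attack the α,β-epoxy ketone. The fallback sets out from 8 and returns at 9. t-BuOK (1.1 equiv, t-BuOH/THF, 0 °C) forms the extended dienolate of the side-chain enone, which adds through C7 to C16 (intramolecular vinylogous Michael, no nucleophilic catalyst). This gives the deconjugated 7-acetyl-2β,3β-epoxy-4β,15-dimethyl-16βH-cis-hydrind-5-en-1-one F2. DBU (CH2Cl2, rt) then moves the double bond into conjugation to give 9.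

Step 12 (macrocyclisation). The triflate is hindered, the ring is 11-membered, and Pd(0) could ionise the vinyl epoxide. The fallback sets out from 19 and returns at 20. Oxidation (NaBO3·4H2O, THF/H2O) gives the diol (9S)-20-acetoxy-2β,3β-epoxy-1-(triflyloxy)-1,14-secotrinervita-1(15),8(19)-diene-9,14-diol F3. Selective iodination of the primary hydroxyl (I2, PPh3, imidazole, −20 °C) gives the 14-iodo-1,14-secotrinervitadien-9-ol F4. Intramolecular nickel-catalysed reductive cross-electrophile coupling of the alkyl iodide with the enol triflate (NiBr2·glyme, 4,4′-di-tert-butyl-2,2′-bipyridine, Zn, DMA, syringe-pump addition) then closes the ring to 20.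

**Further compounds**
F1 | step 3 | rac-(1R*,5S*,6R*)-3,5-dimethyl-5-(prop-2-en-1-yl)-7-oxabicyclo[4.1.0]hept-3-en-2-one (racemate of 6; one enantiomer drawn) | C=CC[C@@]1(C)C=C(C)C(=O)[C@@H]2O[C@H]12
F2 | step 5 | 7-acetyl-2β,3β-epoxy-4β,15-dimethyl-16βH-cis-hydrind-5-en-1-one (C7 and C15 epimers) | CC(=O)C1C=C[C@]2(C)[C@H]3O[C@H]3C(=O)C(C)[C@H]12
F3 | step 12 | (9S)-20-acetoxy-2β,3β-epoxy-1-(triflyloxy)-1,14-secotrinervita-1(15),8(19)-diene-9,14-diol | C=C([C@@H](O)CC[C@H](COC(C)=O)CCO)[C@@H]1CC[C@]2(C)[C@H]3O[C@H]3C(OS(=O)(=O)C(F)(F)F)=C(C)[C@H]12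
F4 | step 12 | (9S)-20-acetoxy-2β,3β-epoxy-14-iodo-1-(triflyloxy)-1,14-secotrinervita-1(15),8(19)-dien-9-ol | C=C([C@@H](O)CC[C@H](COC(C)=O)CCI)[C@@H]1CC[C@]2(C)[C@H]3O[C@H]3C(OS(=O)(=O)C(F)(F)F)=C(C)[C@H]12
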